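**Plan**

- Retrosynthesis: the methyl ester C–O bond is cut first (methanolysis of a meso cyclic anhydride), then the cyclobutane bonds C1–C2 and C3–C4, which leaves two molecules of (E)-3-(4-methoxy-3-methyl-2-oxo-2H-pyran-6-yl)but-2-enoic acid. That acid is cut at its C2=C3 alkene (olefination of a 6-acetylpyranone), and the pyranone at C5–C6 and O1–C2 (Claisen condensation and lactonisation).
- Enabling feature: in the ring C1–C2–C3–C4, C1 (CO2H) and C2 (CO2Me) are cis CH carbons and C3 and C4 are quaternary, each carrying a methyl and a pyranone ring. The ring is therefore the head-to-head dimer of one enoic acid, and its two cis carboxyl groups can be held by the peri oxygens of naphthalene-1,8-diol.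
- Forward order: pyranone ring, side-chain alkene, two arms esterified on the template, cyclobutane (with a transient nine-membered dilactone) by light, template removal, anhydride ring, ring opening.
- Stereochemistry: the relative configuration comes from the E alkene geometry (methyl cis, pyranone trans to carboxyl) and the syn stacking of the arms (carboxyls cis). The absolute configuration comes from alkaloid-mediated opening of the meso anhydride.

Key step: step 7

Assumption: quinidine is assumed to open the anhydride at the carbonyl that becomes the methyl ester of the target, by analogy with simple cis-cycloalkane-1,2-dicarboxylic anhydrides; if the sense proves opposite, the pseudo-enantiomeric quinine takes its place in the same step.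

**Route**

Step 1
Reactants: 1 ethyl 2-methylacetoacetate; 2 methyl 2,2-dimethoxypropanoate
Product: 4 6-(1,1-dimethoxyethyl)-4-hydroxy-3-methyl-2H-pyran-2-one, via ethyl 6,6-dimethoxy-2-methyl-3,5-dioxoheptanoate 3 (not isolated)
Conditions: LiN(iPr)2 (3.2 equiv), THF, −78 → 0 °C; 2, −78 °C → rt; AcOH quench; crude in PhMe, DBU, 90 °C
Reagents that add atoms: none
Why: γ-Acylation of the acetoacetate dianion by the non-enolisable, alkoxy-activated ester (crossed Claisen condensation) followed by base-induced enol lactonisation onto the ethyl ester is the standard entry to 6-substituted 4-hydroxy-2-pyranones, and the ketal is inert to both bases.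

Step 2
Reactants: 4 6-(1,1-dimethoxyethyl)-4-hydroxy-3-methyl-2H-pyran-2-one
Product: 5 6-(1,1-dimethoxyethyl)-4-methoxy-3-methyl-2H-pyran-2-one
Conditions: Me2SO4, K2CO3, acetone, reflux
Reagents that add atoms: dimethyl sulfate, COS(=O)(=O)OC
Why: O-Alkylation of the vinylogous acid with a hard methylating agent and K2CO3 in acetone should give the 4-methoxy-2-pyranone rather than the 2-methoxy-4-pyranone isomer, as is usual for 4-hydroxy-2-pyranones.

Step 3
Reactants: 5 6-(1,1-dimethoxyethyl)-4-methoxy-3-methyl-2H-pyran-2-one
Product: 6 6-acetyl-4-methoxy-3-methyl-2H-pyran-2-one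
Conditions: 1 M aq. HCl, THF, 40 °C
Reagents that add atoms: water, O
Why: Acid-catalysed ketal hydrolysis should free the methyl ketone while the pyranone and its vinylogous-ester methoxy group tolerate dilute acid.

Step 4
Reactants: 6 6-acetyl-4-methoxy-3-methyl-2H-pyran-2-one; 7 tert-butyl diethylphosphonoacetate
Product: 8 tert-butyl (E)-3-(4-methoxy-3-methyl-2-oxo-2H-pyran-6-yl)but-2-enoate
Conditions: NaH, THF, 0 °C → rt
Reagents that add atoms: none
Why: Horner–Wadsworth–Emmons olefination of the electron-poor aryl-type methyl ketone should place the bulky tert-butyl ester trans to the larger pyranonyl group under reversible addition, and any minor Z isomer is removed by chromatography.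

Step 5
Reactants: 8 tert-butyl (E)-3-(4-methoxy-3-methyl-2-oxo-2H-pyran-6-yl)but-2-enoate
Product: 9 (E)-3-(4-methoxy-3-methyl-2-oxo-2H-pyran-6-yl)but-2-enoic acid
Conditions: TFA, CH2Cl2, 0 °C → rt
Reagents that add atoms: none
Why: Acidolysis of the tert-butyl ester through the tert-butyl cation (E1 loss of isobutene) frees the acid without hydroxide, which the pyranone would not tolerate, and without touching the alkene geometry.

Step 6
Reactants: 9 (E)-3-(4-methoxy-3-methyl-2-oxo-2H-pyran-6-yl)but-2-enoic acid (2.3 equiv); 10 naphthalene-1,8-diol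
Product: 11 naphthalene-1,8-diyl bis[(E)-3-(4-methoxy-3-methyl-2-oxo-2H-pyran-6-yl)but-2-enoate]
Conditions: EDC·HCl, DMAP (cat.), CH2Cl2, 0 °C → rt, dark
Reagents that add atoms: none
Why: Steglich esterification acylates both peri phenols under mild conditions, as is known for cinnamic acids with this diol, and working cold and in the dark should keep both alkenes conjugated and E.

Step 7
Reactants: 11 naphthalene-1,8-diyl bis[(E)-3-(4-methoxy-3-methyl-2-oxo-2H-pyran-6-yl)but-2-enoate]
Product: 12 naphthalene-1,8-diyl meso-(1R,2S,3R,4S)-3,4-bis(4-methoxy-3-methyl-2-oxo-2H-pyran-6-yl)-3,4-dimethylcyclobutane-1,2-dicarboxylate (cyclic diester; both ester carbons and both methyls on one face, both pyranones on the other)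
Conditions: hν (365 nm), crystalline film under N2, rt
Reagents that add atoms: none
Why: Near-UV excitation of the pyranonyl-enoate chromophore of one arm, beyond the naphthalene absorption, is followed by bonding to the ground-state enoate of the neighbouring arm, which the peri oxygens hold parallel and in register, so that Cα–Cα (C1–C2) and Cβ–Cβ (C3–C4) form in a [2+2] photocycloaddition that is suprafacial on both alkenes. The closest known reaction type is the head-to-head photodimerisation of cinnamic acids bound as diesters to a peri-diol template, and the photodimerisation of β-methyl cinnamate-type enoates such as 4-methylcoumarins shows that two adjacent quaternary carbons can be made this way. The cyclobutane closes by intramolecular cycloaddition between the two tethered alkenes, and the same event closes the nine-membered dilactone ring that contains the template. C1 and C2 are set by the mirror-related syn stacking of the arms, which puts both ester carbons on one face, and C3 and C4 are set by the E geometry of each alkene, transferred stereospecifically so that each methyl ends cis and each pyranone trans to the carboxyl of its own former alkene. The step needs head-to-head regioselectivity, chemoselectivity for the exocyclic alkene over the pyranone C5–C6 bond, and cycloaddition faster than E/Z isomerisation; the tether secures the first two by proximity, and irradiation in the crystal, where rotation about the excited C=C bond is restricted, secures the third.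

Step 8
Reactants: 12 template-bridged meso cyclobutane diester
Product: 13 meso-(1R,2S,3R,4S)-3,4-bis(4-methoxy-3-methyl-2-oxo-2H-pyran-6-yl)-3,4-dimethylcyclobutane-1,2-dicarboxylic acid
Conditions: LiOH·H2O, THF/H2O, 0 °C, N2; then 1 M HCl
Reagents that add atoms: lithium hydroxide, [Li+].[OH-]
Why: Saponification by acyl–oxygen cleavage should take the two aryl esters, which are far more electrophilic than the vinylogous-carbonate-like pyranone lactones, quickly enough at 0 °C that the α-CH centres are not epimerised and the pyranones are not opened.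

Step 9
Reactants: 13 meso cis-diacid
Product: 14 meso-(1R,5S,6R,7S)-6,7-bis(4-methoxy-3-methyl-2-oxo-2H-pyran-6-yl)-6,7-dimethyl-3-oxabicyclo[3.2.0]heptane-2,4-dione
Conditions: Ac2O, 80 °C
Reagents that add atoms: none
Why: Cyclodehydration through the mixed acetic anhydride closes the five-membered anhydride, which only the cis-1,2-diacid can form, and leaves all four stereocentres untouched.

Step 10
Reactants: 14 meso anhydride
Product: 15 (1S,2R,3S,4R)-2-(methoxycarbonyl)-3,4-bis(4-methoxy-3-methyl-2-oxo-2H-pyran-6-yl)-3,4-dimethylcyclobutane-1-carboxylic acid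
Conditions: quinidine (1.1 equiv), MeOH (3 equiv), PhMe/CH2Cl2, −55 °C; then 1 M HCl wash
Reagents that add atoms: methanol, CO
Why: Cinchona alkaloid-mediated enantiotopos-selective methanolysis of a meso cyclic anhydride (general-base delivery of methanol by the quinuclidine nitrogen) should open only one of the two mirror-related carbonyls, so the four existing stereocentres become non-equivalent and the absolute configuration of 15 is fixed without creating a new centre.

**Compound list**

1 | ethyl 2-methylacetoacetate (ethyl 2-methyl-3-oxobutanoate) | CCOC(=O)C(C)C(C)=O | starting material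
2 | methyl 2,2-dimethoxypropanoate | COC(=O)C(C)(OC)OC | starting material
3 | ethyl 6,6-dimethoxy-2-methyl-3,5-dioxoheptanoate (formed and cyclised in the flask) | CCOC(=O)C(C)C(=O)CC(=O)C(C)(OC)OC | intermediate
4 | 6-(1,1-dimethoxyethyl)-4-hydroxy-3-methyl-2H-pyran-2-one | COC(C)(OC)c1cc(O)c(C)c(=O)o1 | intermediate
5 | 6-(1,1-dimethoxyethyl)-4-methoxy-3-methyl-2H-pyran-2-one | COC(C)(OC)c1cc(OC)c(C)c(=O)o1 | intermediate
6 | 6-acetyl-4-methoxy-3-methyl-2H-pyran-2-one | CC(=O)c1cc(OC)c(C)c(=O)o1 | intermediate
7 | tert-butyl diethylphosphonoacetate | CCOP(=O)(OCC)CC(=O)OC(C)(C)C | starting material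
8 | tert-butyl (E)-3-(4-methoxy-3-methyl-2-oxo-2H-pyran-6-yl)but-2-enoate | C/C(c1cc(OC)c(C)c(=O)o1)=C\C(=O)OC(C)(C)C | intermediate
9 | (E)-3-(4-methoxy-3-methyl-2-oxo-2H-pyran-6-yl)but-2-enoic acid | C/C(c1cc(OC)c(C)c(=O)o1)=C\C(=O)O | intermediate
10 | naphthalene-1,8-diol | Oc1cccc2cccc(O)c12 | starting material
11 | naphthalene-1,8-diyl bis[(E)-3-(4-methoxy-3-methyl-2-oxo-2H-pyran-6-yl)but-2-enoate] | C/C(c1cc(OC)c(C)c(=O)o1)=C\C(=O)Oc2cccc3cccc(OC(=O)/C=C(\C)c4cc(OC)c(C)c(=O)o4)c23 | intermediate
12 | naphthalene-1,8-diyl meso-(1R,2S,3R,4S)-3,4-bis(4-methoxy-3-methyl-2-oxo-2H-pyran-6-yl)-3,4-dimethylcyclobutane-1,2-dicarboxylate (template-bridged cyclic diester) | O=C(Oc3cccc4cccc(O5)c34)[C@@H]1[C@H](C5=O)[C@@](C)(c2cc(OC)c(C)c(=O)o2)[C@@]1(C)c1cc(OC)c(C)c(=O)o1 | intermediate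
13 | meso-(1R,2S,3R,4S)-3,4-bis(4-methoxy-3-methyl-2-oxo-2H-pyran-6-yl)-3,4-dimethylcyclobutane-1,2-dicarboxylic acid | OC(=O)[C@@H]1[C@H](C(=O)O)[C@@](C)(c2cc(OC)c(C)c(=O)o2)[C@@]1(C)c1cc(OC)c(C)c(=O)o1 | intermediate
14 | meso-(1R,5S,6R,7S)-6,7-bis(4-methoxy-3-methyl-2-oxo-2H-pyran-6-yl)-6,7-dimethyl-3-oxabicyclo[3.2.0]heptane-2,4-dione | O=C3OC(=O)[C@@H]1[C@H]3[C@@](C)(c2cc(OC)c(C)c(=O)o2)[C@@]1(C)c1cc(OC)c(C)c(=O)o1 | intermediate
15 | (1S,2R,3S,4R)-2-(methoxycarbonyl)-3,4-bis(4-methoxy-3-methyl-2-oxo-2H-pyran-6-yl)-3,4-dimethylcyclobutane-1-carboxylic acid (CNP0481603.1) | COC(=O)[C@@H]1[C@H](C(=O)O)[C@@](C)(c2cc(OC)c(C)c(=O)o2)[C@@]1(C)c1cc(OC)c(C)c(=O)o1 | target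

**Step count and risks**

Total steps: 10. Longest linear sequence: 10 steps (from 1 and 2 to 15).

Step 7 is the most exposed. The two arms may crystallise out of register so that no cycloaddition occurs. Dilute solution irradiation at 365 nm would be tried first, but there E/Z isomerisation and addition across the pyranone C5–C6 bond may compete with the wanted closure. The fallback drops the covalent template and sets out from acid 9. Two equivalents of 9 are crystallised with ethane-1,2-diamine to give the double salt ethane-1,2-diammonium bis[(E)-3-(4-methoxy-3-methyl-2-oxo-2H-pyran-6-yl)but-2-enoate] F1. In such salts the diammonium ion lays pairs of carboxylates side by side, an arrangement known to steer cinnamic acids to head-to-head cis dimers. Irradiation of the solid should give the ethane-1,2-diammonium salt of the cyclobutane diacid F2, and acidification returns the route at 13.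

Step 10 may fail by weak differentiation of the two carbonyls, by a sense of induction opposite to the one assumed, or by sluggish attack at carbonyls flanked by quaternary carbons. The fallback sets out from 14. Methanolysis with achiral DMAP should give the racemate, that is 15 together with its antipode (1R,2S,3R,4S)-2-(methoxycarbonyl)-3,4-bis(4-methoxy-3-methyl-2-oxo-2H-pyran-6-yl)-3,4-dimethylcyclobutane-1-carboxylic acid F3. Preparative chromatography on a chiral stationary phase then separates the two, and the route is rejoined at 15 independently of any alkaloid model.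

Step 6 may suffer deconjugation of the activated β-methyl enoic acid through a vinylketene, or may stall after the first acylation because of peri crowding. The fallback sets out from 9 and 10 and avoids amine-activated acyl species. Acid 9 is converted with cyanuric fluoride and pyridine into (E)-3-(4-methoxy-3-methyl-2-oxo-2H-pyran-6-yl)but-2-enoyl fluoride F4. Diol 10 is silylated with hexamethyldisilazane to 1,8-bis(trimethylsilyloxy)naphthalene F5. Fluoride-catalysed coupling of the two (catalytic Bu4NF, MeCN) should then give diester 11 under essentially neutral conditions.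

**Further compounds**

F1 | step 7 | ethane-1,2-diammonium bis[(E)-3-(4-methoxy-3-methyl-2-oxo-2H-pyran-6-yl)but-2-enoate] | C/C(c1cc(OC)c(C)c(=O)o1)=C\C(=O)[O-].C/C(c1cc(OC)c(C)c(=O)o1)=C\C(=O)[O-].[NH3+]CC[NH3+]
F2 | step 7 | ethane-1,2-diammonium meso-(1R,2S,3R,4S)-3,4-bis(4-methoxy-3-methyl-2-oxo-2H-pyran-6-yl)-3,4-dimethylcyclobutane-1,2-dicarboxylate | [O-]C(=O)[C@@H]1[C@H](C(=O)[O-])[C@@](C)(c2cc(OC)c(C)c(=O)o2)[C@@]1(C)c1cc(OC)c(C)c(=O)o1.[NH3+]CC[NH3+]
F3 | step 10 | (1R,2S,3R,4S)-2-(methoxycarbonyl)-3,4-bis(4-methoxy-3-methyl-2-oxo-2H-pyran-6-yl)-3,4-dimethylcyclobutane-1-carboxylic acid (antipode of 15) | COC(=O)[C@H]1[C@@H](C(=O)O)[C@](C)(c2cc(OC)c(C)c(=O)o2)[C@]1(C)c1cc(OC)c(C)c(=O)o1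
F4 | step 6 | (E)-3-(4-methoxy-3-methyl-2-oxo-2H-pyran-6-yl)but-2-enoyl fluoride | C/C(c1cc(OC)c(C)c(=O)o1)=C\C(F)=O
F5 | step 6 | 1,8-bis(trimethylsilyloxy)naphthalene | C[Si](C)(C)Oc1cccc2cccc(O[Si](C)(C)C)c12
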